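# Proposed total synthesis of CNP0304150.3 by a lactone Ireland–Claisen rearrangement

## Analysis of the target

The target is a trans-fused decalin, numbered here C1 (ring ketone), C2, C3, C4, ring-fusion C4a, C5, C6, C7, C8 and ring-fusion C8a; ring A holds C1–C4 and ring B holds C5–C8. Ring A carries the C1 ketone between two tertiary carbinols (C2 with a methyl group, C8a at the fusion), a sec-butyl group at C3 and a quaternary C4 bearing a methyl group and an (E)-3-methoxyacryloyl group. Ring B carries a methyl group at C5 and a tertiary carbinol at C7. There are eight stereocentres: the hydroxyls at C2, C7 and C8a and the C4 methyl lie on one face, while the sec-butyl group, the C4 acyl group, the C4a hydrogen and the C5 methyl lie on the other. The sec-butyl group is therefore cis to the acyl group, and its own (S) centre sits outside the ring. The β-methoxy enone is a vinylogous ester that will not survive acid or carbon nucleophiles, the α,α'-dihydroxy ketone can undergo acyloin shifts, and the tertiary alcohols can eliminate. The main difficulty is the contiguous array C2–C3–C4–C4a–C5, above all the bond between quaternary C4 and tertiary C3, which carries a branched substituent. The strategy rests on one feature: C4 bears an acyl carbon and adjoins C3, so the C3–C4 bond can be made by a [3,3] shift in which the acyl carbon is a lactone carbonyl, C1 is the lactone carbinol carbon and C1–C2=C3 is an (E)-alkenyl group on it.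

## Retrosynthetic reasoning

**Enol ether C–O bond (31 to 30).** The methoxy enone is the most fragile group and is removed first. Cutting the methoxy group from the enone β-carbon leads to terminal ynone 30. The forward step must add a methoxy group in conjugate fashion under non-acidic conditions and give the (E)-isomer.

**C1 and C2 oxygen atoms (30 to 29 to 28).** Both carbonyl groups of 30 are traced to secondary carbinols in pentaol 29, so a single oxidation makes the ring ketone and the ynone together. The C1–O and C2–O bonds are then cut together back to the C1=C2 alkene of 28. This alkene is what the sigmatropic step leaves behind, and the C8a hydroxyl is allylic to it and on the face where the C2 hydroxyl must go. The forward step has to be a hydroxyl-directed cis-dihydroxylation.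

**Side-chain C–C bond (28 to 27 to 26 to 25).** The bond between the carbinol carbon and the alkyne is cut to give neopentyl aldehyde 27 and an ethynyl nucleophile. The aldehyde carbon is traced through alcohol 26 to the ester carbon of 25, so the carboxyl carbon delivered by the key step becomes the acyl carbon of the target. The forward steps act on a very hindered position and therefore use small reagents.

**C7 methyl group (25 to 24).** The C7–CH3 bond is cut to give ketone 24. The forward addition must come from the equatorial direction so that the new hydroxyl is cis to the C8a hydroxyl.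

**Ring B (24 to 22 to 19 and 20).** The C8–C8a bond is an aldol bond and the C4a–C5 bond a conjugate-addition bond; both lie next to the C8a carbonyl carbon of enone 19. Enone 20 supplies C5–C8 and the C5 methyl group. The forward steps must set C4a, C5 and C8a from the C3/C4 pair already present.

**Functional-group adjustments (19 to 18 to 17).** The C8a ketone is masked as the dithiane of 18, and the ester is traced to acid 17.

**Key disconnection (17 to 14).** The C3–C4 bond is cut and the C1–O bond re-formed, which gives alkenyl lactone 14. This is the only bond joining the quaternary and the branched tertiary carbon. Making it inside a cyclic array removes the questions of enolate geometry and facial choice, so the carbinol centre and the (E)-alkene fix both new centres.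

**Lactone C–O bond and carbinol centre (14 to 13 to 12).** The lactone is opened to hydroxy ester 13, whose carbinol centre comes from ketone 12 by catalyst-controlled reduction.

**C4a–C8a bond (12 to 10 and 11).** The acyl dithiane carbon of 10 is the nucleophile and acrylate 11 the acceptor. Compound 11 brings C4a, C4, the C4 methyl and the carboxyl carbon at the right oxidation level, so no oxidation is needed later in the presence of sulfur.

**C1–C8a bond (10 to 9 to 6 and 7).** Dithiane 7 acts as an acyl-anion equivalent for C8a and adds to enal 6; oxidation of 9 gives 10.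

**C2=C3 alkene (6 to 5 to 4 to 1 and 2).** The alkene is cut by a Wittig transform to the aldehyde derived from 1 and ylide 2. The sec-butyl centre comes from the chiral pool, and the olefination must give the (E)-alkene that the key step needs.

## Alternatives that were turned down

**Alternative 1:** The disconnection cuts C2–C3 and C4–C4a of ring A together, with ring B and its C5 and C7 centres made beforehand. In the forward direction an EtAlCl2-promoted Diels–Alder reaction between a silyloxydiene mounted on ring B and a chiral trisubstituted enal would give octalin silyl enol ether A1.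
- For: it is convergent, it brings the ring-B stereocentres ready-made, it sets C3, C4 and C4a in one step, and its enol ether is well placed for oxidation to the C8a carbinol and C1 ketone. On convergence it is stronger than the chosen route.
- Against: the C4–C4a bond joins a quaternary carbon to a ring carbon flanked by the C5 methyl in an intermolecular step between a diene with a fully substituted terminus and a β-branched, α,α-disubstituted dienophile. Facial choice on the diene rests on C5 alone, and endo/exo choice decides C3/C4 against C4a. The C4 methyl must be carried as a formyl group and deoxygenated later, the C2 oxygen must be added afterwards to a congested ring, and a free tertiary alcohol must survive the Lewis acid.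
- Comparison: the chosen route gives up convergence for a unimolecular key step with a single possible geometry. In it the C4 methyl and acyl carbon arrive in final form and the C1=C2 alkene is left where oxygen is needed.

**Alternative 2:** The disconnection cuts C4a–C8a and C5–C6 of ring B, ring A arising as the tether ring with a diisopropylsilylene bridge between the C2 and C8a oxygen atoms. On heating, a silyloxydiene and a propenyl dienophile would combine to give the silylene-bridged octalinone A2.
- For: both rings close at once, C4a, C5 and C8a are set together, and the two carbinol oxygen atoms are in place and tied cis. It forms more bonds per step and has a shorter endgame than the chosen route.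
- Against: the cyclisation substrate must already contain C2, C3 and C4, including the quaternary/tertiary C3–C4 pair, in an open chain, so the hardest bond is left to acyclic stereocontrol. The dienophile is unactivated and attached to a quaternary carbon, so high temperatures are needed, while the diene is an enol derivative of an α-diketone. The trans fusion depends on one of two tether conformations, and ring B emerges with a C7=C8 alkene whose hydration must still set C7.
- Comparison: the chosen route solves the C3–C4 problem first and through a fixed geometry. It then adds each remaining centre one at a time on a rigid ring, at the cost of more steps.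

**Alternative 3:** The disconnection cuts C2–C3 (Prins) and the C4–methyl bond (pinacol shift), with ring B complete and its diol held as a cyclic carbonate. TiCl4 would activate the C2 carbonyl of an α-diketone on C8a, a (Z)-alkene would attack it, and the C4 cation would be quenched by a methyl shift from the neighbouring silyloxy carbon, which becomes the acetyl group of decalin methyl ketone A3.
- For: ring A, the C2 carbinol, C3 and the quaternary C4 with its acetyl group appear in one cascade, and the C1 ketone is already present. Its endgame (formylation and O-methylation) is the shortest of all, shorter than that of the chosen route.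
- Against: it needs a stereodefined (Z)-trisubstituted alkene bearing the sec-butyl group. Three stereocentres come from a cationic cascade whose facial choices are not enforced by a cyclic array. The C4 cation sits next to the sec-butyl methine, so a hydride shift that destroys that centre, or elimination, can compete with methyl migration. The two carbonyl groups of the dione must also be told apart.
- Comparison: the chosen route forms the same quaternary centre by a concerted suprafacial shift with no cationic intermediate, and pays for this with a longer sequence after the key step.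

Key step: step 9

## Route

Remark (assumption): in step 7 the fully substituted dithianyl carbon is taken to act as the larger ketone substituent towards the oxazaborolidine.
Remark: 12, 13 and 14 are carried as mixtures at the methyl-bearing carbon next to the ester or lactone carbonyl, a centre that becomes planar in step 9; in 24–31 the locants are those of the target as defined in the analysis.

Step 1
Reactants: 1 (S)-2-methylbutan-1-ol; 2 ethyl 2-(triphenylphosphoranylidene)propanoate
Product: 4 ethyl (2E,4S)-2,4-dimethylhex-2-enoate, via (S)-2-methylbutanal 3 (not isolated)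
Conditions: TEMPO (cat.), PhI(OAc)2, CH2Cl2, rt; then 2, rt
Reagents that add atoms: none
Why: One-pot oxoammonium oxidation and Wittig olefination: the non-basic medium lets the stabilised ylide trap the configurationally labile α-branched aldehyde 3 as it forms, the α-methyl ylide should give the (E)-trisubstituted enoate, and the stereocentre of 1 is carried over unchanged.

Step 2
Reactants: 4 ethyl (2E,4S)-2,4-dimethylhex-2-enoate
Product: 5 (2E,4S)-2,4-dimethylhex-2-en-1-ol
Conditions: i-Bu2AlH, CH2Cl2, −78 °C
Reagents that add atoms: none
Why: Hydride 1,2-reduction of the conjugated ester gives the allylic alcohol without touching the alkene or the stereocentre.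

Step 3
Reactants: 5 (2E,4S)-2,4-dimethylhex-2-en-1-ol
Product: 6 (2E,4S)-2,4-dimethylhex-2-enal
Conditions: MnO2, CH2Cl2, rt
Reagents that add atoms: none
Why: Selective allylic oxidation on MnO2 under neutral conditions, which should not isomerise the (E)-alkene or epimerise the γ-centre.

Step 4
Reactants: 7 1,3-dithiane; 6 (2E,4S)-2,4-dimethylhex-2-enal
Product: 9 (2E,4S)-1-(1,3-dithian-2-yl)-2,4-dimethylhex-2-en-1-ol (both C1 epimers), via 2-lithio-1,3-dithiane 8 (not isolated)
Conditions: n-BuLi, THF, −30 °C; then 6, −78 °C
Reagents that add atoms: none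
Why: Corey–Seebach umpolung: the lithiated dithiane adds 1,2 to the enal in THF without polar cosolvent; the carbinol centre is left uncontrolled because it is oxidised in step 5.

Step 5
Reactants: 9 (2E,4S)-1-(1,3-dithian-2-yl)-2,4-dimethylhex-2-en-1-ol
Product: 10 (2E,4S)-1-(1,3-dithian-2-yl)-2,4-dimethylhex-2-en-1-one
Conditions: SO3·pyridine, DMSO, i-Pr2NEt, CH2Cl2, 0 °C
Reagents that add atoms: none
Why: Parikh–Doering (activated DMSO) oxidation tolerates the thioacetal, where hypervalent iodine or chlorine oxidants would attack sulfur, and delivers the 2-acyl dithiane.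

Step 6
Reactants: 10 (2E,4S)-1-(1,3-dithian-2-yl)-2,4-dimethylhex-2-en-1-one; 11 methyl methacrylate
Product: 12 methyl 3-{2-[(2E,4S)-2,4-dimethylhex-2-enoyl]-1,3-dithian-2-yl}-2-methylpropanoate (both C2 epimers)
Conditions: Cs2CO3 (0.2 equiv), DMF, rt
Reagents that add atoms: none
Why: Michael addition: the dithiane C–H of 10, acidified by the carbonyl and two sulfur atoms, is removed by carbonate and the soft enolate adds through carbon to the acrylate, creating the fully substituted C8a. The weak base should leave the γ-centre of the enone alone, and the new α-methyl centre is erased in step 9.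

Step 7
Reactants: 12 methyl 3-{2-[(2E,4S)-2,4-dimethylhex-2-enoyl]-1,3-dithian-2-yl}-2-methylpropanoate
Product: 13 methyl 3-{2-[(1R,2E,4S)-1-hydroxy-2,4-dimethylhex-2-en-1-yl]-1,3-dithian-2-yl}-2-methylpropanoate
Conditions: (S)-2-methyl-CBS-oxazaborolidine (0.3 equiv), BH3·SMe2, THF, −20 °C; MeOH
Reagents that add atoms: none
Why: Corey–Bakshi–Shibata reduction: the ketone should bind the catalyst boron on the side of the planar alkenyl group, away from the fully substituted dithianyl carbon, so the (S)-catalyst delivers hydride to give the (1R)-carbinol, by analogy with aryl methyl ketones with dithianyl in the role of aryl. The low temperature avoids hydroboration of the trisubstituted alkene and the ester is inert to borane.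

Step 8
Reactants: 13 methyl 3-{2-[(1R,2E,4S)-1-hydroxy-2,4-dimethylhex-2-en-1-yl]-1,3-dithian-2-yl}-2-methylpropanoate
Product: 14 (7R)-10-methyl-7-[(2E,4S)-4-methylhex-2-en-2-yl]-8-oxa-1,5-dithiaspiro[5.5]undecan-9-one (both C10 epimers)
Conditions: DBU (cat.), PhMe, 80 °C, 4 Å MS
Reagents that add atoms: none
Why: Base-catalysed intramolecular transesterification (lactonisation): six-membered ring closure is favoured by the geminal dithiane substitution and by removal of methanol, and basic conditions avoid ionisation of the allylic C–O bond next to sulfur.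

Step 9
Reactants: 14 (7R)-10-methyl-7-[(2E,4S)-4-methylhex-2-en-2-yl]-8-oxa-1,5-dithiaspiro[5.5]undecan-9-one
Product: 17 (9S,10R)-9-[(2S)-butan-2-yl]-8,10-dimethyl-1,5-dithiaspiro[5.5]undec-7-ene-10-carboxylic acid, via trimethylsilyl ketene acetal 15 (not isolated), via trimethylsilyl ester 16 (not isolated)
Conditions: LiN(i-Pr)2, Me3SiCl, Et3N, THF, −78 °C to rt; PhMe, 105 °C; 1 M HCl
Reagents that add atoms: none
Why: Ireland–Claisen rearrangement of a lactone silyl ketene acetal: the amide base removes the α-proton of 14 in the presence of Me3SiCl, O-silylation gives cyclic ketene acetal 15 (both α-methyl epimers give the same 15), and on heating the array C4=C(OSi)–O–C1–C2=C3 undergoes a concerted suprafacial [3,3] shift that forms C3–C4, breaks C1–O and leaves silyl ester 16, which is hydrolysed to 17 on work-up. The closest known reaction type is the rearrangement of lactone ketene acetals that carry an alkenyl group on the carbinol carbon, which gives cycloalkene carboxylic acids. Ring A closes in a pericyclic, transannular mode: the new bond spans the lactone from C4 to the alkene terminus C3 through a bicyclo[2.2.2]octane-like transition state, so the six-membered carbocycle (C1, C2, C3, C4, C4a, C8a) replaces the six-membered lactone. Because the ketene acetal double bond is held inside the lactone ring, its geometry is fixed (C4a cis to the ring oxygen) and only a boat arrangement of the six reacting atoms is possible. C3 is controlled by the (E)-geometry of C2=C3, which puts the sec-butyl group outside and hydrogen inside the forming ring, and C4 by the fixed ketene acetal geometry; together they place sec-butyl cis to the carboxyl group. The absolute sense comes from the (7R)-carbinol centre, because C4 must bond to the alkene face that carries the departing oxygen. The only selectivity needed is complete chirality transfer, which the single available transition-state geometry secures; the price is steric, since a quaternary and a branched tertiary carbon are joined, so prolonged heating may be needed.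

Step 10
Reactants: 17 (9S,10R)-9-[(2S)-butan-2-yl]-8,10-dimethyl-1,5-dithiaspiro[5.5]undec-7-ene-10-carboxylic acid
Product: 18 methyl (9S,10R)-9-[(2S)-butan-2-yl]-8,10-dimethyl-1,5-dithiaspiro[5.5]undec-7-ene-10-carboxylate
Conditions: Me3SiCHN2, MeOH/PhMe, 0 °C
Reagents that add atoms: (trimethylsilyl)diazomethane, C[Si](C)(C)C=[N+]=[N-]
Why: Neutral O-methylation of the carboxylic acid (diazoalkane esterification); the free acid would quench the enolates of steps 12 and 13, and no stereocentre is touched.

Step 11
Reactants: 18 methyl (9S,10R)-9-[(2S)-butan-2-yl]-8,10-dimethyl-1,5-dithiaspiro[5.5]undec-7-ene-10-carboxylate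
Product: 19 methyl (1R,2S)-2-[(2S)-butan-2-yl]-1,3-dimethyl-5-oxocyclohex-3-ene-1-carboxylate
Conditions: PhI(OCOCF3)2, MeCN/H2O, 0 °C
Reagents that add atoms: water, O
Why: Oxidative dithioacetal hydrolysis with a hypervalent iodine reagent: sulfur is oxidised, water adds to the thionium ion and the ketone is released. The alkene is already in the conjugated position, so the C8a enone forms directly, and C4 has no α-hydrogen to lose.

Step 12
Reactants: 19 methyl (1R,2S)-2-[(2S)-butan-2-yl]-1,3-dimethyl-5-oxocyclohex-3-ene-1-carboxylate; 20 (E)-pent-3-en-2-one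
Product: 22 methyl (1S,2S,6R)-2-[(2S)-butan-2-yl]-1,3-dimethyl-5-oxo-6-[(2R)-4-oxopentan-2-yl]cyclohex-3-ene-1-carboxylate, via lithium dienolate 21 (not isolated)
Conditions: LiN(i-Pr)2, THF, −78 °C; then 20, −78 °C; AcOH, −78 °C
Reagents that add atoms: none
Why: Michael addition of a kinetic lithium enolate: α'-deprotonation of the enone at C4a gives cross-conjugated dienolate 21, which adds to the β-carbon of 20 and forms C4a–C5. The lower face of 21 carries both the sec-butyl and the ester group, so the acceptor should approach from the face of the C4 methyl group. The (E)-enolate and (E)-enone should react through the lithium-bridged synclinal arrangement with ring carbon C4 anti to the acceptor double bond, which gives the (4aR,5R) relationship (C5 methyl trans to C4 on the future ring B); the cold quench is meant to stop a second conjugate addition onto C2.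

Step 13
Reactants: 22 methyl (1S,2S,6R)-2-[(2S)-butan-2-yl]-1,3-dimethyl-5-oxo-6-[(2R)-4-oxopentan-2-yl]cyclohex-3-ene-1-carboxylate
Product: 24 methyl (3S,4S,4aR,5R,8aS)-3-[(2S)-butan-2-yl]-8a-hydroxy-2,4,5-trimethyl-7-oxo-3,4,4a,5,6,7,8,8a-octahydronaphthalene-4-carboxylate, via lithium enolate 23 (not isolated)
Conditions: LiN(i-Pr)2, THF, −78 to −40 °C; AcOH, −78 °C
Reagents that add atoms: none
Why: Intramolecular aldol addition: the base removes a proton from the methyl group of the methyl ketone (kinetic, least hindered site) and enolate 23 adds to the C8a carbonyl through a chair-like six-membered closure that forms C8–C8a and ring B. C8 should enter from the face opposite the pseudoaxial C4 methyl (equatorial bond at C8a), which gives the trans ring fusion with the C8a hydroxyl on the methyl face; the cold acidic quench avoids retro-aldol cleavage and dehydration.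

Step 14
Reactants: 24 methyl (3S,4S,4aR,5R,8aS)-3-[(2S)-butan-2-yl]-8a-hydroxy-2,4,5-trimethyl-7-oxo-3,4,4a,5,6,7,8,8a-octahydronaphthalene-4-carboxylate
Product: 25 methyl (3S,4S,4aR,5R,7R,8aS)-3-[(2S)-butan-2-yl]-7,8a-dihydroxy-2,4,5,7-tetramethyl-3,4,4a,5,6,7,8,8a-octahydronaphthalene-4-carboxylate
Conditions: MeLi, CeCl3, THF, −78 °C
Reagents that add atoms: methyllithium, [Li]C
Why: Organocerium addition to a ketone: the weakly basic methylcerium reagent should add to the β-hydroxy ketone without enolisation or retro-aldol cleavage and ignore the hindered ester. Axial approach to C7 is blocked by the syn-axial C8a oxygen, so methyl enters equatorially and the new hydroxyl is axial, cis to the C8a hydroxyl.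

Step 15
Reactants: 25 methyl (3S,4S,4aR,5R,7R,8aS)-3-[(2S)-butan-2-yl]-7,8a-dihydroxy-2,4,5,7-tetramethyl-3,4,4a,5,6,7,8,8a-octahydronaphthalene-4-carboxylate
Product: 26 (3S,4S,4aR,5R,7R,8aS)-3-[(2S)-butan-2-yl]-4-(hydroxymethyl)-2,4,5,7-tetramethyl-3,4,4a,5,6,7,8,8a-octahydronaphthalene-7,8a-diol
Conditions: LiAlH4, THF, 0 °C to reflux
Reagents that add atoms: none
Why: Hydride reduction of the neopentyl methyl ester to the primary alcohol; the tertiary alkoxides and the isolated trisubstituted alkene are inert.

Step 16
Reactants: 26 (3S,4S,4aR,5R,7R,8aS)-3-[(2S)-butan-2-yl]-4-(hydroxymethyl)-2,4,5,7-tetramethyl-3,4,4a,5,6,7,8,8a-octahydronaphthalene-7,8a-diol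
Product: 27 (3S,4S,4aR,5R,7R,8aS)-3-[(2S)-butan-2-yl]-7,8a-dihydroxy-2,4,5,7-tetramethyl-3,4,4a,5,6,7,8,8a-octahydronaphthalene-4-carbaldehyde
Conditions: Dess–Martin periodinane, pyridine, CH2Cl2, 0 °C to rt
Reagents that add atoms: none
Why: Dess–Martin oxidation of the only oxidisable (primary) alcohol; the aldehyde has no α-hydrogen, and the buffered, chromium-free oxidant avoids oxidative transposition of the tertiary allylic alcohol.

Step 17
Reactants: 27 (3S,4S,4aR,5R,7R,8aS)-3-[(2S)-butan-2-yl]-7,8a-dihydroxy-2,4,5,7-tetramethyl-3,4,4a,5,6,7,8,8a-octahydronaphthalene-4-carbaldehyde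
Product: 28 (3S,4S,4aR,5R,7R,8aS)-3-[(2S)-butan-2-yl]-4-(1-hydroxyprop-2-yn-1-yl)-2,4,5,7-tetramethyl-3,4,4a,5,6,7,8,8a-octahydronaphthalene-7,8a-diol (both carbinol epimers)
Conditions: HC≡CMgBr (excess), THF, 0 °C to rt
Reagents that add atoms: ethynylmagnesium bromide, C#C[Mg]Br
Why: Grignard addition of the small, linear ethynyl nucleophile to the neopentyl aldehyde, with excess reagent covering the two hydroxyl groups; both carbinol epimers are carried on because the centre is oxidised in step 19.

Step 18
Reactants: 28 (3S,4S,4aR,5R,7R,8aS)-3-[(2S)-butan-2-yl]-4-(1-hydroxyprop-2-yn-1-yl)-2,4,5,7-tetramethyl-3,4,4a,5,6,7,8,8a-octahydronaphthalene-7,8a-diol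
Product: 29 (1S,2S,3R,4S,4aR,5R,7R,8aR)-3-[(2S)-butan-2-yl]-4-(1-hydroxyprop-2-yn-1-yl)-2,4,5,7-tetramethyldecahydronaphthalene-1,2,7,8a-tetrol
Conditions: OsO4 (1.1 equiv), TMEDA, CH2Cl2, −78 °C; then aq. Na2SO3, THF, 40 °C
Reagents that add atoms: osmium tetroxide, O=[Os](=O)(=O)=O
Why: Hydroxyl-directed cis-dihydroxylation: the OsO4–TMEDA complex accepts a hydrogen bond from the allylic C8a hydroxyl and is delivered to the same face of C1=C2 (syn [3+2] addition), which places the C2 hydroxyl cis to the C8a hydroxyl. The C1 configuration does not matter because it is oxidised next, and the alkyne should react far more slowly than the alkene.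

Step 19
Reactants: 29 (1S,2S,3R,4S,4aR,5R,7R,8aR)-3-[(2S)-butan-2-yl]-4-(1-hydroxyprop-2-yn-1-yl)-2,4,5,7-tetramethyldecahydronaphthalene-1,2,7,8a-tetrol
Product: 30 (2S,3R,4S,4aR,5R,7R,8aR)-3-[(2S)-butan-2-yl]-2,7,8a-trihydroxy-2,4,5,7-tetramethyl-4-(prop-2-ynoyl)octahydronaphthalen-1(2H)-one
Conditions: Dess–Martin periodinane (excess), pyridine, CH2Cl2, 0 °C to rt
Reagents that add atoms: none
Why: Dess–Martin oxidation of both secondary alcohols (C1 and the propargylic carbinol) in one operation gives the C1 ketone and the ynone; the three tertiary alcohols cannot be oxidised.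

Step 20
Reactants: 30 (2S,3R,4S,4aR,5R,7R,8aR)-3-[(2S)-butan-2-yl]-2,7,8a-trihydroxy-2,4,5,7-tetramethyl-4-(prop-2-ynoyl)octahydronaphthalen-1(2H)-one
Product: 31 (2S,3R,4S,4aR,5R,7R,8aR)-3-[(2S)-butan-2-yl]-2,7,8a-trihydroxy-4-[(2E)-3-methoxyprop-2-enoyl]-2,4,5,7-tetramethyloctahydronaphthalen-1(2H)-one
Conditions: MeOH, DABCO (cat.), CH2Cl2, rt
Reagents that add atoms: methanol, CO
Why: Amine-catalysed conjugate (oxa-Michael) addition of methanol to the terminal ynone; protonation of the allenolate should give the thermodynamically favoured (E)-β-methoxy enone, and the mild non-acidic conditions spare the α-hydroxy ketone.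

## Compound list

1 | (S)-2-methylbutan-1-ol | CC[C@H](C)CO | starting material
2 | ethyl 2-(triphenylphosphoranylidene)propanoate | CCOC(=O)C(C)=P(c1ccccc1)(c1ccccc1)c1ccccc1 | starting material
3 | (S)-2-methylbutanal | CC[C@H](C)C=O | intermediate (not isolated)
4 | ethyl (2E,4S)-2,4-dimethylhex-2-enoate | CC[C@H](C)/C=C(\C)C(=O)OCC | intermediate
5 | (2E,4S)-2,4-dimethylhex-2-en-1-ol | CC[C@H](C)/C=C(\C)CO | intermediate
6 | (2E,4S)-2,4-dimethylhex-2-enal | CC[C@H](C)/C=C(\C)C=O | intermediate
7 | 1,3-dithiane | C1CSCSC1 | starting material
8 | 2-lithio-1,3-dithiane | [Li]C1SCCCS1 | intermediate (not isolated)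
9 | (2E,4S)-1-(1,3-dithian-2-yl)-2,4-dimethylhex-2-en-1-ol, both C1 epimers | CC[C@H](C)/C=C(\C)C(O)C1SCCCS1 | intermediate
10 | (2E,4S)-1-(1,3-dithian-2-yl)-2,4-dimethylhex-2-en-1-one | CC[C@H](C)/C=C(\C)C(=O)C1SCCCS1 | intermediate
11 | methyl methacrylate | C=C(C)C(=O)OC | starting material
12 | methyl 3-{2-[(2E,4S)-2,4-dimethylhex-2-enoyl]-1,3-dithian-2-yl}-2-methylpropanoate, both C2 epimers | CC[C@H](C)/C=C(\C)C(=O)C1(CC(C)C(=O)OC)SCCCS1 | intermediate
13 | methyl 3-{2-[(1R,2E,4S)-1-hydroxy-2,4-dimethylhex-2-en-1-yl]-1,3-dithian-2-yl}-2-methylpropanoate, both C2 epimers | CC[C@H](C)/C=C(\C)[C@@H](O)C1(CC(C)C(=O)OC)SCCCS1 | intermediate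
14 | (7R)-10-methyl-7-[(2E,4S)-4-methylhex-2-en-2-yl]-8-oxa-1,5-dithiaspiro[5.5]undecan-9-one, both C10 epimers (key-step precursor) | CC1CC2(SCCCS2)[C@H](OC1=O)/C(C)=C/[C@@H](C)CC | intermediate
15 | (7R)-10-methyl-7-[(2E,4S)-4-methylhex-2-en-2-yl]-9-[(trimethylsilyl)oxy]-8-oxa-1,5-dithiaspiro[5.5]undec-9-ene | CC1=C(O[Si](C)(C)C)O[C@H](/C(C)=C/[C@@H](C)CC)C2(SCCCS2)C1 | intermediate (not isolated)
16 | trimethylsilyl (9S,10R)-9-[(2S)-butan-2-yl]-8,10-dimethyl-1,5-dithiaspiro[5.5]undec-7-ene-10-carboxylate | CC[C@H](C)[C@@H]1[C@](C)(C(=O)O[Si](C)(C)C)CC2(SCCCS2)C=C1C | intermediate (not isolated)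
17 | (9S,10R)-9-[(2S)-butan-2-yl]-8,10-dimethyl-1,5-dithiaspiro[5.5]undec-7-ene-10-carboxylic acid (key-step product) | CC[C@H](C)[C@@H]1[C@](C)(C(=O)O)CC2(SCCCS2)C=C1C | intermediate
18 | methyl (9S,10R)-9-[(2S)-butan-2-yl]-8,10-dimethyl-1,5-dithiaspiro[5.5]undec-7-ene-10-carboxylate | CC[C@H](C)[C@@H]1[C@](C)(C(=O)OC)CC2(SCCCS2)C=C1C | intermediate
19 | methyl (1R,2S)-2-[(2S)-butan-2-yl]-1,3-dimethyl-5-oxocyclohex-3-ene-1-carboxylate | CC[C@H](C)[C@@H]1[C@](C)(C(=O)OC)CC(=O)C=C1C | intermediate
20 | (E)-pent-3-en-2-one | C/C=C/C(C)=O | starting material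
21 | lithium dienolate of 19 (C8a(OLi)=C4a and C1=C2) | CC[C@H](C)[C@@H]1[C@](C)(C(=O)OC)C=C(O[Li])C=C1C | intermediate (not isolated)
22 | methyl (1S,2S,6R)-2-[(2S)-butan-2-yl]-1,3-dimethyl-5-oxo-6-[(2R)-4-oxopentan-2-yl]cyclohex-3-ene-1-carboxylate | CC[C@H](C)[C@@H]1[C@](C)(C(=O)OC)[C@@H]([C@H](C)CC(C)=O)C(=O)C=C1C | intermediate
23 | lithium enolate of 22 at the methyl ketone (C7(OLi)=C8H2) | CC[C@H](C)[C@@H]1[C@](C)(C(=O)OC)[C@@H]([C@H](C)CC(=C)O[Li])C(=O)C=C1C | intermediate (not isolated)
24 | methyl (3S,4S,4aR,5R,8aS)-3-[(2S)-butan-2-yl]-8a-hydroxy-2,4,5-trimethyl-7-oxo-3,4,4a,5,6,7,8,8a-octahydronaphthalene-4-carboxylate | CC[C@H](C)[C@@H]1[C@](C)(C(=O)OC)[C@H]2[C@H](C)CC(=O)C[C@]2(O)C=C1C | intermediate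
25 | methyl (3S,4S,4aR,5R,7R,8aS)-3-[(2S)-butan-2-yl]-7,8a-dihydroxy-2,4,5,7-tetramethyl-3,4,4a,5,6,7,8,8a-octahydronaphthalene-4-carboxylate | CC[C@H](C)[C@@H]1[C@](C)(C(=O)OC)[C@H]2[C@H](C)C[C@@](C)(O)C[C@]2(O)C=C1C | intermediate
26 | (3S,4S,4aR,5R,7R,8aS)-3-[(2S)-butan-2-yl]-4-(hydroxymethyl)-2,4,5,7-tetramethyl-3,4,4a,5,6,7,8,8a-octahydronaphthalene-7,8a-diol | CC[C@H](C)[C@@H]1[C@](C)(CO)[C@H]2[C@H](C)C[C@@](C)(O)C[C@]2(O)C=C1C | intermediate
27 | (3S,4S,4aR,5R,7R,8aS)-3-[(2S)-butan-2-yl]-7,8a-dihydroxy-2,4,5,7-tetramethyl-3,4,4a,5,6,7,8,8a-octahydronaphthalene-4-carbaldehyde | CC[C@H](C)[C@@H]1[C@](C)(C=O)[C@H]2[C@H](C)C[C@@](C)(O)C[C@]2(O)C=C1C | intermediate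
28 | (3S,4S,4aR,5R,7R,8aS)-3-[(2S)-butan-2-yl]-4-(1-hydroxyprop-2-yn-1-yl)-2,4,5,7-tetramethyl-3,4,4a,5,6,7,8,8a-octahydronaphthalene-7,8a-diol, both carbinol epimers | CC[C@H](C)[C@@H]1[C@](C)(C(O)C#C)[C@H]2[C@H](C)C[C@@](C)(O)C[C@]2(O)C=C1C | intermediate
29 | (1S,2S,3R,4S,4aR,5R,7R,8aR)-3-[(2S)-butan-2-yl]-4-(1-hydroxyprop-2-yn-1-yl)-2,4,5,7-tetramethyldecahydronaphthalene-1,2,7,8a-tetrol | CC[C@H](C)[C@@H]1[C@](C)(C(O)C#C)[C@H]2[C@H](C)C[C@@](C)(O)C[C@]2(O)[C@@H](O)[C@@]1(C)O | intermediate
30 | (2S,3R,4S,4aR,5R,7R,8aR)-3-[(2S)-butan-2-yl]-2,7,8a-trihydroxy-2,4,5,7-tetramethyl-4-(prop-2-ynoyl)octahydronaphthalen-1(2H)-one | CC[C@H](C)[C@@H]1[C@](C)(C(=O)C#C)[C@H]2[C@H](C)C[C@@](C)(O)C[C@]2(O)C(=O)[C@@]1(C)O | intermediate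
31 | (2S,3R,4S,4aR,5R,7R,8aR)-3-[(2S)-butan-2-yl]-2,7,8a-trihydroxy-4-[(2E)-3-methoxyprop-2-enoyl]-2,4,5,7-tetramethyloctahydronaphthalen-1(2H)-one | CC[C@H](C)[C@@H]1[C@](C)(C(=O)/C=C/OC)[C@H]2[C@H](C)C[C@@](C)(O)C[C@]2(O)C(=O)[C@@]1(C)O | target

## Step count and least certain steps

Total step count: 20. Longest linear sequence: 20 steps, from 1 to 31; the other starting materials (2, 7, 11, 20) are used as purchased.

**Step 9 (key step).** The most likely failure is a slow rearrangement, because a quaternary and a branched tertiary carbon are pressed together in the boat transition state. Prolonged heating then gives time for loss of the silyl group back to 14, for C-silylation, or for decomposition of the ketene acetal. The fallback sets out from 13 and returns at 18. The carbinol of 13 is converted with methyl chloroformate and pyridine into the allylic methyl carbonate F1. The ester enolate of F1 is formed with LiN(SiMe3)2 and cyclised with Pd(PPh3)4 (zerovalent palladium) in THF in an intramolecular Tsuji–Trost allylic alkylation. Ionisation anti to the carbonate and attack of the enolate on C3 anti to palladium form the six-membered ring with the C1=C2 alkene and the same C3 configuration. The C4 configuration would then depend on the approach of an enolate of undefined geometry, so C4 epimers would have to be separated at 18.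

**Step 7.** The most likely failure is weak or reversed discrimination of the two carbonyl faces, because both ketone substituents are bulky, together with slow hydride delivery to a carbonyl next to a fully substituted carbon. The fallback sets out from 12 and returns at 14. Luche reduction (NaBH4, CeCl3·7H2O, MeOH) gives 13 together with its C1 epimer, methyl 3-{2-[(1S,2E,4S)-1-hydroxy-2,4-dimethylhex-2-en-1-yl]-1,3-dithian-2-yl}-2-methylpropanoate F2. Lactonisation as in step 8 gives 14 and the (7S)-lactone F3, which are diastereomers because of the fixed sec-butyl centre and would be separated by chromatography. F3 is recycled by methanolysis to F2 and Parikh–Doering oxidation back to 12.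

**Step 12.** The most likely failure is continuation of the adduct enolate into a second, intramolecular conjugate addition onto C2, which would give a bicyclo[2.2.2]octanone. Addition to the carbonyl group of 20, proton transfer to its acidic methyl group and an insufficient facial bias at C4a are further risks. The fallback sets out from 19 and returns at 22. Dienolate 21 is added to ethyl 2-acetylbut-2-enoate (from ethyl acetoacetate and acetaldehyde by Knoevenagel condensation). The adduct is the β-keto ester F4, whose stabilised enolate should not add to the hindered C2. Krapcho dealkoxycarbonylation (LiCl, wet DMSO, 140 °C) then gives 22. With this doubly activated acceptor the C5 configuration is less predictable, and C4a can equilibrate during the decarboxylation.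

**Step 13.** The most likely failure is reversal of the lithium aldolate, or proton exchange that forms the C6 or C4a enolate and so opens other closures. Closure to the cis-fused ketol is also possible if ring A reacts from its other half-chair. The fallback sets out from 22 and returns at 24. The methyl ketone is converted under kinetic conditions (LiN(i-Pr)2, Me3SiCl, THF, −78 °C) into the trimethylsilyl enol ether F5. F5 is closed by an intramolecular Mukaiyama aldol addition (TiCl4, CH2Cl2, −78 °C), in which the Lewis acid activates the C8a carbonyl and the titanium aldolate does not revert.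

**Step 18.** The most likely failure is slow osmylation of a hindered trisubstituted alkene whose directed face also carries the axial C4 methyl group. Oxidation of the alkyne, undirected attack from the other face, or binding of the reagent by the other three hydroxyl groups could then compete. The fallback sets out from 25 and returns at 29, and it moves the dihydroxylation forward to the simplest substrate. Diol ester 25 is treated with OsO4 and TMEDA as in step 18 to give the tetraol ester F6. LiAlH4 reduces the ester to the pentaol F7. TEMPO with PhI(OAc)2, which is selective for the primary alcohol, gives the aldehyde F8. Ethynylmagnesium bromide then gives 29.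

## Further compounds

F1 | step 9 | methyl 3-{2-[(1R,2E,4S)-1-[(methoxycarbonyl)oxy]-2,4-dimethylhex-2-en-1-yl]-1,3-dithian-2-yl}-2-methylpropanoate | CC[C@H](C)/C=C(\C)[C@@H](OC(=O)OC)C1(CC(C)C(=O)OC)SCCCS1
F2 | step 7 | methyl 3-{2-[(1S,2E,4S)-1-hydroxy-2,4-dimethylhex-2-en-1-yl]-1,3-dithian-2-yl}-2-methylpropanoate | CC[C@H](C)/C=C(\C)[C@H](O)C1(CC(C)C(=O)OC)SCCCS1
F3 | step 7 | (7S)-10-methyl-7-[(2E,4S)-4-methylhex-2-en-2-yl]-8-oxa-1,5-dithiaspiro[5.5]undecan-9-one | CC1CC2(SCCCS2)[C@@H](OC1=O)/C(C)=C/[C@@H](C)CC
F4 | step 12 | methyl (1S,2S,6R)-2-[(2S)-butan-2-yl]-6-[3-(ethoxycarbonyl)-4-oxopentan-2-yl]-1,3-dimethyl-5-oxocyclohex-3-ene-1-carboxylate (side-chain C2 as in 22, C3 epimers) | CC[C@H](C)[C@@H]1[C@](C)(C(=O)OC)[C@@H]([C@H](C)C(C(C)=O)C(=O)OCC)C(=O)C=C1C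
F5 | step 13 | methyl (1S,2S,6R)-2-[(2S)-butan-2-yl]-1,3-dimethyl-5-oxo-6-{(2R)-4-[(trimethylsilyl)oxy]pent-4-en-2-yl}cyclohex-3-ene-1-carboxylate | CC[C@H](C)[C@@H]1[C@](C)(C(=O)OC)[C@@H]([C@H](C)CC(=C)O[Si](C)(C)C)C(=O)C=C1C
F6 | step 18 | methyl (1S,2S,3R,4S,4aR,5R,7R,8aR)-3-[(2S)-butan-2-yl]-1,2,7,8a-tetrahydroxy-2,4,5,7-tetramethyldecahydronaphthalene-4-carboxylate | CC[C@H](C)[C@@H]1[C@](C)(C(=O)OC)[C@H]2[C@H](C)C[C@@](C)(O)C[C@]2(O)[C@@H](O)[C@@]1(C)O
F7 | step 18 | (1S,2S,3R,4S,4aR,5R,7R,8aR)-3-[(2S)-butan-2-yl]-4-(hydroxymethyl)-2,4,5,7-tetramethyldecahydronaphthalene-1,2,7,8a-tetrol | CC[C@H](C)[C@@H]1[C@](C)(CO)[C@H]2[C@H](C)C[C@@](C)(O)C[C@]2(O)[C@@H](O)[C@@]1(C)O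
F8 | step 18 | (1S,2S,3R,4S,4aR,5R,7R,8aR)-3-[(2S)-butan-2-yl]-1,2,7,8a-tetrahydroxy-2,4,5,7-tetramethyldecahydronaphthalene-4-carbaldehyde | CC[C@H](C)[C@@H]1[C@](C)(C=O)[C@H]2[C@H](C)C[C@@](C)(O)C[C@]2(O)[C@@H](O)[C@@]1(C)O
A1 | alternative 1 | octalin tert-butyldimethylsilyl enol ether (C8a=C1) with formyl and (4-methoxybenzyloxy)methyl groups at C4 | CC[C@H](C)[C@@H]1[C@](C=O)(COCc3ccc(OC)cc3)[C@H]2[C@H](C)C[C@@](C)(O)CC2=C(O[Si](C)(C)C(C)(C)C)[C@H]1C
A2 | alternative 2 | octalinone methyl ester with a diisopropylsilylene bridge between the C2 and C8a oxygen atoms and a C7=C8 alkene | CC[C@H](C)[C@@H]1[C@](C)(C(=O)OC)[C@H]2[C@H](C)CC(C)=C[C@]2(O[Si]5(C(C)C)C(C)C)C(=O)[C@@]1(C)O5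
A3 | alternative 3 | decalin C4 methyl ketone with a cyclic carbonate across the C7 and C8a oxygen atoms | CC[C@H](C)[C@@H]1[C@](C)(C(C)=O)[C@H]2[C@H](C)C[C@@](C)(OC(=O)O3)C[C@]23C(=O)[C@@]1(C)O
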